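**Plan**

- Cuts: first the C7–CH2 bond of the methylene bridge (benzofuran numbering, pyranone atoms primed), which separates a 4-hydroxypyranone from a C7-unsubstituted acyl dihydrobenzofuran; then the three arene bonds C3a–C7a, C4–C5 and C6–C7 at once; then the alkynyl C–O, C3–alkyne and acyl–alkyne bonds of the two open-chain partners.
- Enabling feature: around the benzene ring the oxygen-bearing carbons C4, C6 and C7a alternate with C3a, C5 and C7, so the ring is the head-to-tail trimer of three 1-oxygenated alkynes, and two of these are already tied together by the O1–C2–C3 unit of the dihydrofuran ring.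
- Forward: tert-butoxyethyne, made once from trichloroethylene, serves both partners: as its sodium acetylide it opens an (R)-epoxide that supplies C2–C3, and as its Grignard reagent it acylates a Weinreb amide. After ethynylation of O1, a rhodium-catalysed [2+2+2] cycloaddition of the diyne with the tert-butoxy ynone closes the benzene and the dihydrofuran ring together.
- Afterwards the isopropenyl group is unveiled (hydrogenolysis, dehydration), the tert-butyl ethers are cleaved, and the pyranone ring, built separately from 3-pentanone and malonyl dichloride, is attached to C7 by a Mannich-type methylene transfer.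
- Stereochemistry: C2 comes from hydrolytic kinetic resolution of a terminal epoxide whose C2–O bond is never broken afterwards; the acyl α-carbon comes from (R)-2-methylbutanoic acid and passes only through non-enolising steps.

Key step: step 11

Remark on the chemistry: an alkynyl ether on a carbon that also carries the isopropenyl group is an allyl alkynyl ether and would rearrange [3,3]-sigmatropically to a ketene below room temperature. C2 therefore carries a 2-(benzyloxy)propan-2-yl group until both rings are closed, and the alkene is made afterwards.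

**Route**

Step 1
Reactants: 1 2-methylbut-3-en-2-ol
Product: 2 benzyl 2-methylbut-3-en-2-yl ether
Conditions: NaH, BnBr, Bu4NI (cat.), THF/DMF, 0 °C → rt
Reagents that add atoms: benzyl bromide, BrCc1ccccc1
Why: Williamson ether synthesis on the tertiary sodium alkoxide; the benzyl group cannot migrate to the neighbouring oxygen later and is removable by hydrogenolysis at a stage where no alkene is present.

Step 2
Reactants: 2 benzyl 2-methylbut-3-en-2-yl ether
Product: 3 rac-2-[2-(benzyloxy)propan-2-yl]oxirane
Conditions: mCPBA, CH2Cl2, 0 °C → rt (prolonged)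
Reagents that add atoms: meta-chloroperoxybenzoic acid, OOC(=O)c1cccc(Cl)c1
Why: Prilezhaev epoxidation of the only alkene; the monosubstituted double bond is slow but there is no competing oxidisable site.

Step 3
Reactants: 3 rac-2-[2-(benzyloxy)propan-2-yl]oxirane
Product: 4 (R)-2-[2-(benzyloxy)propan-2-yl]oxirane
Conditions: (S,S)-(salen)Co(OAc) (trivalent cobalt, 1–2 mol%; salen = N,N′-bis(3,5-di-tert-butylsalicylidene)cyclohexane-1,2-diamine dianion), H2O (0.55 equiv), THF, 0 °C → rt; unreacted epoxide separated from the diol
Reagents that add atoms: none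
Why: Jacobsen hydrolytic kinetic resolution: the cobalt complex should hydrolyse the (S)-epoxide at its CH2 terminus and leave the (R)-epoxide, which sets C2 of the target; by analogy with simple terminal epoxides the (S,S)-complex retains the enantiomer that corresponds spatially to (S)-propylene oxide, which here is named R because the oxygen-bearing substituent outranks the ring CH2, and the sense is to be confirmed on the recovered epoxide (otherwise the (R,R)-complex is used).

Step 4
Reactants: 5 trichloroethylene
Product: 6 (E)-1-tert-butoxy-1,2-dichloroethene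
Conditions: KOtBu, THF, −40 °C → rt (slow addition, inert atmosphere; dichloroacetylene forms transiently)
Reagents that add atoms: potassium tert-butoxide, CC(C)(C)[O-].[K+]
Why: tert-butoxide dehydrochlorinates trichloroethylene to dichloroacetylene and adds to it in anti fashion, the standard entry to (E)-1,2-dichlorovinyl ethers as alkynyl ether precursors.

Step 5
Reactants: 6 (E)-1-tert-butoxy-1,2-dichloroethene
Product: 8 tert-butoxyethyne, via lithium tert-butoxyacetylide 7 (not isolated)
Conditions: n-BuLi (2.05 equiv), Et2O, −78 → −40 °C; H2O, −78 → 0 °C; organic phase dried (K2CO3), distilled cold at reduced pressure, kept at −20 °C as a titrated stock solution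
Reagents that add atoms: none
Why: dehydrochlorination to the chloroalkynyl ether and chlorine–lithium exchange give the acetylide, and its cold protonation gives the free alkynyl ether, the standard dichlorovinyl-ether route to 1-alkoxyalkynes; the product is handled cold because tert-butyl alkynyl ethers lose isobutene on warming.

Step 6
Reactants: 8 tert-butoxyethyne; 4 (R)-2-[2-(benzyloxy)propan-2-yl]oxirane
Product: 10 (R)-2-(benzyloxy)-6-(tert-butoxy)-2-methylhex-5-yn-3-ol, via sodium tert-butoxyacetylide 9 (not isolated)
Conditions: NaNH2 (1.2 equiv), liq. NH3/THF, −40 °C; then 4, −33 °C (reflux), NH3 allowed to evaporate slowly to rt; NH4Cl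
Reagents that add atoms: none
Why: sodium alkoxyacetylides are alkylated by primary halides and terminal epoxides in liquid ammonia, and the SN2 opening occurs at the unhindered CH2 terminus, so the C2 stereocentre is not involved.

Step 7
Reactants: 10 (R)-2-(benzyloxy)-6-(tert-butoxy)-2-methylhex-5-yn-3-ol; 5 trichloroethylene
Product: 11 (R)-2-(benzyloxy)-6-(tert-butoxy)-3-{[(E)-1,2-dichloroethenyl]oxy}-2-methylhex-5-yne
Conditions: KH, THF, 0 °C; Cl2C=CHCl, −50 °C → rt
Reagents that add atoms: none
Why: the potassium alkoxide adds to dichloroacetylene generated in situ (the same addition as in step 4), an established way to place an alkyne precursor on a hindered secondary alcohol without touching its C–O bond.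

Step 8
Reactants: 11 (R)-2-(benzyloxy)-6-(tert-butoxy)-3-{[(E)-1,2-dichloroethenyl]oxy}-2-methylhex-5-yne
Product: 13 (R)-2-(benzyloxy)-6-(tert-butoxy)-3-(ethynyloxy)-2-methylhex-5-yne, via lithium alkynyl ether 12 (not isolated)
Conditions: n-BuLi (2.2 equiv), THF, −78 → −40 °C; H2O, −78 °C; Et3N-deactivated silica, stored cold
Reagents that add atoms: none
Why: dehydrochlorination and chlorine–lithium exchange give the lithium alkynyl ether, which is protonated cold; the O-bearing carbon now has only sp3 neighbours, so no sigmatropic rearrangement is open to the ethynyl ether.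

Step 9
Reactants: 14 (R)-2-methylbutanoic acid
Product: 16 (R)-N-methoxy-N,2-dimethylbutanamide, via acyl imidazole 15 (not isolated)
Conditions: CDI, CH2Cl2, 0 °C → rt; then MeNHOMe·HCl, rt
Reagents that add atoms: N,O-dimethylhydroxylamine hydrochloride, CNOC.Cl
Why: amide formation through the acyl imidazole; an α-alkyl acid without further activation should not racemise under these near-neutral conditions.

Step 10
Reactants: 8 tert-butoxyethyne; 16 (R)-N-methoxy-N,2-dimethylbutanamide
Product: 18 (R)-1-(tert-butoxy)-4-methylhex-1-yn-3-one, via bromomagnesium tert-butoxyacetylide 17 (not isolated)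
Conditions: 8 (1.3 equiv), EtMgBr (1.2 equiv), THF, 0 °C → rt; then 16, 0 °C; cold aq. NaH2PO4; used promptly, kept below rt
Reagents that add atoms: none
Why: Weinreb ketone synthesis with the alkynyl Grignard reagent obtained by deprotonating 8 with EtMgBr: the chelated magnesium adduct persists until the cold buffered quench, which prevents over-addition, and the weakly basic magnesium acetylide should leave the α-stereocentre alone.

Step 11
Reactants: 13 (R)-2-(benzyloxy)-6-(tert-butoxy)-3-(ethynyloxy)-2-methylhex-5-yne; 18 (R)-1-(tert-butoxy)-4-methylhex-1-yn-3-one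
Product: 19 (R)-1-{(R)-2-[2-(benzyloxy)propan-2-yl]-4,6-di-tert-butoxy-2,3-dihydro-1-benzofuran-5-yl}-2-methylbutan-1-one
Conditions: [Rh(cod)2]BF4 (5 mol%), rac-BINAP (5 mol%) (pre-treated with H2 in CH2Cl2, then Ar), 18 (2 equiv), slow addition of 13, CH2Cl2, rt
Reagents that add atoms: none
Why: Proposed new method: the cationic monovalent rhodium–bisphosphine fragment should bind both alkynes of the 1,6-diyne 13 and couple them oxidatively to a rhodacyclopentadiene of trivalent rhodium, which forms C3a–C7a and so closes the dihydrofuran ring O1–C2–C3–C3a–C7a by intramolecular alkyne–alkyne coupling across the three-atom tether, after which insertion of ynone 18 and C–C reductive elimination form C4–C5 and C6–C7 and close the benzene ring as a formal [2+2+2] cycloaddition. The closest known reaction type is the cationic rhodium/BINAP-catalysed [2+2+2] cycloaddition of 1,6-diynes with electron-poor alkynes and with alkynyl ethers at room temperature; three oxygenated alkynes in one such event have not been shown. No stereocentre is formed: C2 and the acyl α-carbon are spectators, no base is present, and the temperature stays near 20 °C, below the onset of retro-ene loss of isobutene from the tert-butyl alkynyl ethers. The step needs the ynone to enter with its acyl-bearing carbon C5 on C4 and its tert-butoxy carbon C6 on the unsubstituted C7: the push–pull polarisation of 18 (electrophilic C6, nucleophilic C5) matches the head-to-tail pattern, the reverse orientation would put two tert-butoxy groups on neighbouring carbons, and the rhodium–C7 bond is the less hindered site for insertion. Cross-trimerisation rather than homo-trimerisation should be secured by the tether, which makes oxidative coupling within 13 faster than any intermolecular pairing, by slow addition of 13 to excess 18, and by the reluctance of the fully substituted ynone to trimerise with itself. No alkene is present at this stage, so the catalyst has no competing π-system.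

Step 12
Reactants: 19 (R)-1-{(R)-2-[2-(benzyloxy)propan-2-yl]-4,6-di-tert-butoxy-2,3-dihydro-1-benzofuran-5-yl}-2-methylbutan-1-one
Product: 20 (R)-1-[(R)-4,6-di-tert-butoxy-2-(2-hydroxypropan-2-yl)-2,3-dihydro-1-benzofuran-5-yl]-2-methylbutan-1-one
Conditions: H2 (1 atm), Pd/C, EtOAc, rt
Reagents that add atoms: none
Why: hydrogenolysis of the benzyl ether at the one stage that contains neither alkene nor alkyne; the doubly ortho-substituted aryl ketone and the aryl tert-butyl ethers should be inert.

Step 13
Reactants: 20 (R)-1-[(R)-4,6-di-tert-butoxy-2-(2-hydroxypropan-2-yl)-2,3-dihydro-1-benzofuran-5-yl]-2-methylbutan-1-one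
Product: 21 (R)-1-[(R)-4,6-di-tert-butoxy-2-(prop-1-en-2-yl)-2,3-dihydro-1-benzofuran-5-yl]-2-methylbutan-1-one
Conditions: Burgess reagent (MeO2C–N(−)–SO2–N(+)Et3), toluene, 50–60 °C
Reagents that add atoms: none
Why: Burgess dehydration: the sulfamate ester of the tertiary alcohol collapses by syn-elimination, and removal of one of six methyl hydrogens should be preferred over the single C2–H, whose loss would give an enol ether, so the isopropenyl group results and C2 is untouched.

Step 14
Reactants: 21 (R)-1-[(R)-4,6-di-tert-butoxy-2-(prop-1-en-2-yl)-2,3-dihydro-1-benzofuran-5-yl]-2-methylbutan-1-one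
Product: 22 (R)-1-[(R)-4,6-dihydroxy-2-(prop-1-en-2-yl)-2,3-dihydro-1-benzofuran-5-yl]-2-methylbutan-1-one
Conditions: TFA (10 equiv), CH2Cl2, 0 °C, short reaction time, Ar sparge
Reagents that add atoms: none
Why: acidolysis of aryl tert-butyl ethers with loss of isobutene is especially easy here because each ether oxygen is ortho to the ketone and the freed phenols are hydrogen-bonded; the dilute, cold and brief treatment is meant to spare the isopropenyl group and the allylic C2–O1 bond.

Step 15
Reactants: 23 3-pentanone
Product: 24 3-(trimethylsilyloxy)pent-2-ene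
Conditions: LiN(iPr)2, THF, −78 °C; Me3SiCl, −78 °C → rt
Reagents that add atoms: chlorotrimethylsilane, C[Si](C)(C)Cl
Why: kinetic enolisation and O-silylation; the enol ether geometry has no bearing on the next step.

Step 16
Reactants: 24 3-(trimethylsilyloxy)pent-2-ene; 25 malonyl dichloride
Product: 26 6-ethyl-4-hydroxy-5-methyl-2H-pyran-2-one
Conditions: Et2O, −78 °C → rt; aqueous work-up
Reagents that add atoms: none
Why: C-acylation of the silyl enol ether by one acid chloride function gives a β-diketone acid chloride whose enol oxygen closes the six-membered lactone, a known pyranone synthesis from silyl enol ethers and malonyl dichloride.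

Step 17
Reactants: 26 6-ethyl-4-hydroxy-5-methyl-2H-pyran-2-one; 22 (R)-1-[(R)-4,6-dihydroxy-2-(prop-1-en-2-yl)-2,3-dihydro-1-benzofuran-5-yl]-2-methylbutan-1-one
Product: 29 6-ethyl-3-{[(2R)-4,6-dihydroxy-5-[(2R)-2-methylbutanoyl]-2-(prop-1-en-2-yl)-2,3-dihydro-1-benzofuran-7-yl]methyl}-4-hydroxy-5-methyl-2H-pyran-2-one (target CNP0199358.1), via Mannich base 27 (not isolated), via methylidene pyrandione 28 (not isolated)
Conditions: 26, Me2N=CH2(+) I(−) (1.0 equiv), CHCl3, rt; then 22, 50 °C
Reagents that add atoms: N,N-dimethylmethyleneiminium iodide (Eschenmoser's salt), C=[N+](C)C.[I-]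
Why: Mannich reaction at the nucleophilic C3′ of the pyranone, thermal loss of dimethylamine to the methylidene dione and Friedel–Crafts-type conjugate addition of C7, the only free ring position of the acylphloroglucinol, a sequence known for methylene-bridged phloroglucinol–pyranone natural products; forming the Mannich base first should suppress the symmetrical dimers.

**Compound list**

1 | 2-methylbut-3-en-2-ol | C=CC(C)(C)O | starting material
2 | benzyl 2-methylbut-3-en-2-yl ether | C=CC(C)(C)OCc1ccccc1 | intermediate
3 | rac-2-[2-(benzyloxy)propan-2-yl]oxirane | CC(C)(OCc1ccccc1)C1CO1 | intermediate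
4 | (R)-2-[2-(benzyloxy)propan-2-yl]oxirane | CC(C)(OCc1ccccc1)[C@H]1CO1 | intermediate
5 | trichloroethylene | ClC=C(Cl)Cl | starting material
6 | (E)-1-tert-butoxy-1,2-dichloroethene | CC(C)(C)O/C(Cl)=C\Cl | intermediate
7 | lithium tert-butoxyacetylide | [Li]C#COC(C)(C)C | intermediate (not isolated)
8 | tert-butoxyethyne (tert-butyl ethynyl ether) | C#COC(C)(C)C | intermediate
9 | sodium tert-butoxyacetylide | [Na]C#COC(C)(C)C | intermediate (not isolated)
10 | (R)-2-(benzyloxy)-6-(tert-butoxy)-2-methylhex-5-yn-3-ol | CC(C)(OCc1ccccc1)[C@H](O)CC#COC(C)(C)C | intermediate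
11 | (R)-2-(benzyloxy)-6-(tert-butoxy)-3-{[(E)-1,2-dichloroethenyl]oxy}-2-methylhex-5-yne | CC(C)(OCc1ccccc1)[C@H](O/C(Cl)=C\Cl)CC#COC(C)(C)C | intermediate
12 | (R)-2-(benzyloxy)-6-(tert-butoxy)-3-[(lithioethynyl)oxy]-2-methylhex-5-yne | CC(C)(OCc1ccccc1)[C@H](OC#C[Li])CC#COC(C)(C)C | intermediate (not isolated)
13 | (R)-2-(benzyloxy)-6-(tert-butoxy)-3-(ethynyloxy)-2-methylhex-5-yne | CC(C)(OCc1ccccc1)[C@H](OC#C)CC#COC(C)(C)C | intermediate
14 | (R)-2-methylbutanoic acid | CC[C@@H](C)C(=O)O | starting material
15 | (R)-1-(1H-imidazol-1-yl)-2-methylbutan-1-one | CC[C@@H](C)C(=O)n1ccnc1 | intermediate (not isolated)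
16 | (R)-N-methoxy-N,2-dimethylbutanamide | CC[C@@H](C)C(=O)N(C)OC | intermediate
17 | bromomagnesium tert-butoxyacetylide | Br[Mg]C#COC(C)(C)C | intermediate (not isolated)
18 | (R)-1-(tert-butoxy)-4-methylhex-1-yn-3-one | CC(C)(C)OC#CC(=O)[C@H](C)CC | intermediate
19 | (R)-1-{(R)-2-[2-(benzyloxy)propan-2-yl]-4,6-di-tert-butoxy-2,3-dihydro-1-benzofuran-5-yl}-2-methylbutan-1-one | CC(C)(OCc1ccccc1)[C@H]1Cc2c(OC(C)(C)C)c(C(=O)[C@H](C)CC)c(OC(C)(C)C)cc2O1 | intermediate
20 | (R)-1-[(R)-4,6-di-tert-butoxy-2-(2-hydroxypropan-2-yl)-2,3-dihydro-1-benzofuran-5-yl]-2-methylbutan-1-one | CC(C)(O)[C@H]1Cc2c(OC(C)(C)C)c(C(=O)[C@H](C)CC)c(OC(C)(C)C)cc2O1 | intermediate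
21 | (R)-1-[(R)-4,6-di-tert-butoxy-2-(prop-1-en-2-yl)-2,3-dihydro-1-benzofuran-5-yl]-2-methylbutan-1-one | C=C(C)[C@H]1Cc2c(OC(C)(C)C)c(C(=O)[C@H](C)CC)c(OC(C)(C)C)cc2O1 | intermediate
22 | (R)-1-[(R)-4,6-dihydroxy-2-(prop-1-en-2-yl)-2,3-dihydro-1-benzofuran-5-yl]-2-methylbutan-1-one | C=C(C)[C@H]1Cc2c(O)c(C(=O)[C@H](C)CC)c(O)cc2O1 | intermediate
23 | 3-pentanone | CCC(=O)CC | starting material
24 | 3-(trimethylsilyloxy)pent-2-ene (E/Z mixture, geometry immaterial) | CC=C(CC)O[Si](C)(C)C | intermediate
25 | malonyl dichloride | O=C(Cl)CC(=O)Cl | starting material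
26 | 6-ethyl-4-hydroxy-5-methyl-2H-pyran-2-one | CCc1oc(=O)cc(O)c1C | intermediate
27 | 3-[(dimethylamino)methyl]-6-ethyl-4-hydroxy-5-methyl-2H-pyran-2-one (formed as its hydroiodide) | CCc1oc(=O)c(CN(C)C)c(O)c1C | intermediate (not isolated)
28 | 6-ethyl-5-methyl-3-methylidene-2H-pyran-2,4(3H)-dione | CCC1=C(C)C(=O)C(=C)C(=O)O1 | intermediate (not isolated)
29 | 6-ethyl-3-{[(2R)-4,6-dihydroxy-5-[(2R)-2-methylbutanoyl]-2-(prop-1-en-2-yl)-2,3-dihydro-1-benzofuran-7-yl]methyl}-4-hydroxy-5-methyl-2H-pyran-2-one | C=C(C)[C@H]1Cc2c(O)c(C(=O)[C@H](C)CC)c(O)c(Cc3c(O)c(C)c(CC)oc3=O)c2O1 | target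

**Count and risks**

Total step count: 17. Longest linear sequence: 11 steps (steps 1, 2, 3, 6, 7, 8, 11, 12, 13, 14, 17).

Steps most likely to fail:

1. Step 11 (the step proposed as a new method). The ynone may insert in the reverse orientation, the diyne may oligomerise with itself, the terminal alkynyl ether may divert the catalyst, or the tert-butyl alkynyl ethers may lose isobutene before they cyclise. The fallback uses known chemistry only and builds the dihydrofuran ring on a preformed arene. It sets out from acid 14, which oxalyl chloride/cat. DMF converts into (R)-2-methylbutanoyl chloride F1. Friedel–Crafts acylation of commercial phloroglucinol (AlCl3, PhNO2/CH2Cl2, 0 °C → rt) should give (R)-2-methyl-1-(2,4,6-trihydroxyphenyl)butan-1-one F2. A Nickl-type annulation with commercial (E)-1,4-dibromo-2-methylbut-2-ene (K2CO3, acetone) follows: C-alkylation of the ring, then SN2′ closure through the hydroxyl para to the acyl group. This should give diphenol 22, where the fallback rejoins the route before step 17. In this variant C2 forms without control, so 22 is expected together with its C2 epimer, (R)-1-[(S)-4,6-dihydroxy-2-(prop-1-en-2-yl)-2,3-dihydro-1-benzofuran-5-yl]-2-methylbutan-1-one F3, and the two diastereomers would have to be separated by preparative HPLC.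

2. Step 14. Acid may do more than cleave the ethers: the tert-butyl cation may re-alkylate the electron-rich C7 position, acid may add to the isopropenyl group, or the allylic C2–O1 bond may ionise with loss of configuration. The fallback changes the order of events so that acid never meets the alkene. It sets out from tertiary alcohol 20. TFA in CH2Cl2 (cold and brief; a cation trap can be added freely, since no alkene is present) would give (R)-1-[(R)-4,6-dihydroxy-2-(2-hydroxypropan-2-yl)-2,3-dihydro-1-benzofuran-5-yl]-2-methylbutan-1-one F4. Ac2O/pyridine should acetylate only the two phenols, giving (R)-2-(2-hydroxypropan-2-yl)-5-[(R)-2-methylbutanoyl]-2,3-dihydro-1-benzofuran-4,6-diyl diacetate F5. Burgess dehydration as in step 13 would give (R)-5-[(R)-2-methylbutanoyl]-2-(prop-1-en-2-yl)-2,3-dihydro-1-benzofuran-4,6-diyl diacetate F6. Methanolysis (K2CO3 cat., MeOH, 0 °C) then returns the route at 22.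

3. Step 8. Butyllithium may deprotonate the propargylic CH2 next to the tert-butoxyalkyne (isomerisation to an allenyl ether) or the benzylic position before both chlorines are removed, and the terminal alkynyl ether may hydrate or fragment to a ketene during isolation. The fallback builds the ethynyl ether from a formate, so that fast bromine–lithium exchange initiates the alkyne formation. It sets out from alcohol 10. Acetic formic anhydride/pyridine would give (R)-2-(benzyloxy)-6-(tert-butoxy)-2-methylhex-5-yn-3-yl formate F7. Dibromomethylenation of the formate carbonyl (Ph3P, CBr4, Et3N-buffered, CH2Cl2, 0 °C) would give (R)-2-(benzyloxy)-6-(tert-butoxy)-3-[(2,2-dibromoethenyl)oxy]-2-methylhex-5-yne F8. n-BuLi (2 equiv, THF, −78 °C) should then give, by bromine–lithium exchange and Fritsch–Buttenberg–Wiechell-type rearrangement, the same lithium alkynyl ether 12, and a cold aqueous quench returns the route at 13.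

**Further compounds**

F1 | step 11 | (R)-2-methylbutanoyl chloride | CC[C@@H](C)C(Cl)=O
F2 | step 11 | (R)-2-methyl-1-(2,4,6-trihydroxyphenyl)butan-1-one | CC[C@@H](C)C(=O)c1c(O)cc(O)cc1O
F3 | step 11 | (R)-1-[(S)-4,6-dihydroxy-2-(prop-1-en-2-yl)-2,3-dihydro-1-benzofuran-5-yl]-2-methylbutan-1-one | C=C(C)[C@@H]1Cc2c(O)c(C(=O)[C@H](C)CC)c(O)cc2O1
F4 | step 14 | (R)-1-[(R)-4,6-dihydroxy-2-(2-hydroxypropan-2-yl)-2,3-dihydro-1-benzofuran-5-yl]-2-methylbutan-1-one | CC(C)(O)[C@H]1Cc2c(O)c(C(=O)[C@H](C)CC)c(O)cc2O1
F5 | step 14 | (R)-2-(2-hydroxypropan-2-yl)-5-[(R)-2-methylbutanoyl]-2,3-dihydro-1-benzofuran-4,6-diyl diacetate | CC(C)(O)[C@H]1Cc2c(OC(C)=O)c(C(=O)[C@H](C)CC)c(OC(C)=O)cc2O1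
F6 | step 14 | (R)-5-[(R)-2-methylbutanoyl]-2-(prop-1-en-2-yl)-2,3-dihydro-1-benzofuran-4,6-diyl diacetate | C=C(C)[C@H]1Cc2c(OC(C)=O)c(C(=O)[C@H](C)CC)c(OC(C)=O)cc2O1
F7 | step 8 | (R)-2-(benzyloxy)-6-(tert-butoxy)-2-methylhex-5-yn-3-yl formate | CC(C)(OCc1ccccc1)[C@H](OC=O)CC#COC(C)(C)C
F8 | step 8 | (R)-2-(benzyloxy)-6-(tert-butoxy)-3-[(2,2-dibromoethenyl)oxy]-2-methylhex-5-yne | CC(C)(OCc1ccccc1)[C@H](OC=C(Br)Br)CC#COC(C)(C)C
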